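Take a closed, stirred vessel at constant volume and temperature, charged with starting material alone.

    starting material → product (k1 = 4.7 × 10⁻⁶ /s)
    starting material + product → 2 product (k2 = 0.34 /M/s)
    crystals ⇌ product, rate k3*(cs3 - [product]) while solid is left; crystals form when [product] > cs3 (cs3 = 2.0 mM, k3 = 1.0 /s)

starting material 0.050 M; time 12 min

* the state of affairs at 12 min: stopped, and by what, or still going (forward and back rates have come level / it is still moving / all of the starting material has reacted)
* product at 12 min, in percent of the starting material charged

- product is meant together with its crystals
- solid, in amounts per volume of the solution: crystals
- the reaction counts as stopped when no species that holds the starting material changes by six tenths of a point or more over the second half of the time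
- run time (flask): 12 min

Order the time constants, fastest first, and freeze what finishes early. Once crystals exist, they exchange with the solution in 1.00 s. At full charge, dissolved product multiplies with time constant τ = 58.8 s, much longer than that exchange time. The uncatalysed step is far slower, with a half-life of 41 h, so treat it as a seed. The seed is the ratio of the uncatalysed constant to the autocatalytic one, 0.0138 mM. Growing from it, dissolved product needs ln(146) time constants to reach solubility, which is 4.88 min. That uses 4.00% of the charge, so hold starting material at its charge until then.

Now freeze dissolved product at 2.0 mM. Define the frozen rate constant kf as the uncatalysed constant plus the autocatalytic constant times solubility: 0.0411 /min. Starting material then decays pseudo-first-order, with time constant 24.3 min, and crystals answer much faster than that. The remaining 7.12 min is shorter than this time constant, so my reckoning says still moving. Decaying the remaining 96.0% gives me 28.3% product.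

The forecast says it is still moving, with 28.5% product, between 27.5% and 29.5%. Its ground is that “crystallisation pins dissolved product” near 2.0 mM. My figure lies 0.20 percentage points below its value.

The simulation of this flask says it is still moving, with 28.5% product. Its ratio of making to using up dissolved product reads 0.999 at 7.65 min. Run kf on to 120 min in this flask: it gives 99.2%, and the longer run gives 99.2%.

Take the neighbour flask with 0.20 M of starting material. The sum in kf contains no charge, so keep it. There τ becomes 14.7 s, onset comes at 1.22 min, and the reckoning gives 36.4% product. That flask gives 38.0%.

(The numbers of this flask were drawn at random within sensible limits; the result is computed.)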